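**Retrosynthetic overview**

1. Target 20 ⇐ acid 19 (O‑methylation) ⇐ C19 silyl ether 16 (one‑flask desilylation and oxidation) ⇐ 3β‑alcohol 14 (Barton–McCombie); the C3 oxygen is only the trace of the cyclization trigger.
2. 14 ⇐ acyclic epoxy triene 13 by one cation–olefin cascade: ring A closes first (C4–C5), ring B second (C9–C10), and the C8 cation ends as the 8(17)‑olefin. The palmitate side chain is already in place and its allylic ester keeps C13=C14 out of the cascade.
3. A Sharpless epoxide is the initiating electrophile, because a proton would attack the internal olefins and not the one that carries the C19 oxygen. The Z geometry of that olefin puts C19 axial, and the tartrate fixes the absolute sense of every ring stereocentre.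
4. 13 ⇐ (14Z)‑16‑hydroxygeranylgeranyl palmitate 11 ⇐ B‑alkyl Suzuki coupling of the 9‑BBN adduct of diene 6 with (Z)‑iodo alcohol 9.
5. 6 ⇐ farnesyl palmitate 3 (allylic oxidation, then oxidation–methylenation) ⇐ farnesol 1 + palmitoyl chloride 2; 9 ⇐ propargyl alcohol 7.

Assumption: the SMILES is read as the normal‑series labdane (4S,5R,9S,10R), methyl isocupressate 15‑O‑palmitate, with the ester carbon C19 axial and cis to the C10 methyl; labdane numbering is used for these carbons in the acyclic precursors too.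

**Route**

Step 1
Reactants: 1 (2E,6E)-farnesol; 2 palmitoyl chloride
Product: 3 (2E,6E)-3,7,11-trimethyldodeca-2,6,10-trien-1-yl hexadecanoate
Conditions: Et3N, DMAP (catalytic), CH2Cl2, 0 °C to rt
Reagents that add atoms: none
Why: Acylation of the primary allylic alcohol by the acid chloride (nucleophilic acyl substitution under DMAP catalysis) installs the palmitate at the start, where it later deactivates the C13=C14 olefin, and no stereocentre is formed.

Step 2
Reactants: 3 (2E,6E)-3,7,11-trimethyldodeca-2,6,10-trien-1-yl hexadecanoate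
Product: 4 (2E,6E,10E)-12-hydroxy-3,7,11-trimethyldodeca-2,6,10-trien-1-yl hexadecanoate
Conditions: SeO2 (0.3 equiv), t-BuOOH (3 equiv), salicylic acid (catalytic), CH2Cl2, 0 °C to rt
Reagents that add atoms: selenium dioxide O=[Se]=O; tert-butyl hydroperoxide CC(C)(C)OO
Why: Catalytic Riley allylic oxidation (ene reaction followed by a [2,3]-shift) attacks the E-methyl group of the terminal and most electron-rich trisubstituted olefin and gives the E allylic alcohol, while the olefin next to the ester is deactivated.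

Step 3
Reactants: 4 (2E,6E,10E)-12-hydroxy-3,7,11-trimethyldodeca-2,6,10-trien-1-yl hexadecanoate
Product: 6 (2E,6E,10E)-3,7,11-trimethyltrideca-2,6,10,12-tetraen-1-yl hexadecanoate, via enal 5 (not isolated)
Conditions: MnO2 (10 equiv), Ph3PCH3Br (1.5 equiv), MTBD (2 equiv), 4 Å molecular sieves, THF, reflux
Reagents that add atoms: methyltriphenylphosphonium bromide C[P+](c1ccccc1)(c1ccccc1)c1ccccc1.[Br-]
Why: Tandem oxidation–Wittig olefination, in which MnO2 oxidises the allylic alcohol to the E-enal and the unstabilised ylide traps it at once, gives the 1,3-diene without changing the olefin geometry or touching the ester.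

Step 4
Reactants: 7 propargyl alcohol
Product: 9 (Z)-3-iodo-2-methylprop-2-en-1-ol, via alkenylmagnesium chelate 8 (not isolated)
Conditions: MeMgBr (2.5 equiv), CuI (10 mol%), THF, −10 °C to rt; then I2, −5 °C
Reagents that add atoms: methylmagnesium bromide C[Mg]Br; iodine II
Why: Copper-catalysed anti-carbomagnesiation of the propargylic alkoxide gives a five-membered magnesium chelate, so iodinolysis with retention places iodine cis to the CH2OH group and fixes the Z geometry.

Step 5
Reactants: 6 (2E,6E,10E)-3,7,11-trimethyltrideca-2,6,10,12-tetraen-1-yl hexadecanoate; 9 (Z)-3-iodo-2-methylprop-2-en-1-ol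
Product: 11 (2E,6E,10E,14Z)-16-hydroxy-3,7,11,15-tetramethylhexadeca-2,6,10,14-tetraen-1-yl hexadecanoate, via alkylborane 10 (not isolated)
Conditions: 9-BBN (1.2 equiv), THF, 0 °C to rt; then 9, Pd(dppf)Cl2 (5 mol%), AsPh3 (5 mol%), Cs2CO3 (3 equiv), DMF/H2O, rt
Reagents that add atoms: none
Why: Anti-Markovnikov hydroboration by 9-BBN occurs only at the monosubstituted terminus of the diene, and the B-alkyl Suzuki–Miyaura coupling then joins C2 to C3 with retention of the Z geometry of the iodide, the geometry that later makes C19 axial.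

Step 6
Reactants: 11 (2E,6E,10E,14Z)-16-hydroxy-3,7,11,15-tetramethylhexadeca-2,6,10,14-tetraen-1-yl hexadecanoate
Product: 13 (2E,6E,10E)-13-[(2S,3R)-3-(tert-butyldimethylsilyloxymethyl)-3-methyloxiran-2-yl]-3,7,11-trimethyltrideca-2,6,10-trien-1-yl hexadecanoate, via epoxy alcohol 12 (not isolated)
Conditions: Ti(OiPr)4 (0.2 equiv), D-(−)-diethyl tartrate (0.24 equiv), t-BuOOH (2 equiv), 4 Å molecular sieves, CH2Cl2, −20 °C; then imidazole, TBSCl, DMAP (catalytic), −20 °C to rt
Reagents that add atoms: tert-butyl hydroperoxide CC(C)(C)OO; tert-butyldimethylsilyl chloride CC(C)(C)[Si](C)(C)Cl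
Why: Sharpless asymmetric epoxidation is directed by the allylic hydroxyl to the one olefin that carries it, D-(−)-tartrate delivers oxygen to the face that gives the (2S,3R)-oxirane (C3 S and C4 R, the sense of natural (3S)-oxidosqualene), and silylation in the same flask protects the primary alcohol.

Step 7
Reactants: 13 (2E,6E,10E)-13-[(2S,3R)-3-(tert-butyldimethylsilyloxymethyl)-3-methyloxiran-2-yl]-3,7,11-trimethyltrideca-2,6,10-trien-1-yl hexadecanoate
Product: 14 (3S,4S,5R,9S,10R,13E)-19-(tert-butyldimethylsilyloxy)-3-hydroxylabda-8(17),13-dien-15-yl hexadecanoate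
Conditions: MeAlCl2 (2.5 equiv), CH2Cl2, −78 °C, 30 min; then Et3N, aqueous NaHCO3
Reagents that add atoms: none
Why: Lewis-acid-promoted epoxide-initiated cation–olefin bicyclization (biomimetic polyene cyclization of the oxidosqualene type), in which the C5=C10 π bond opens the aluminium-bound epoxide at tertiary C4 with inversion through a chair–chair fold, so that the Z-disposed CH2OTBS becomes axial C19 and the epoxide oxygen the equatorial 3β-OH, the two E olefins give the trans-fused 5α-H/10β-CH3/9α-H array, the allylic ester keeps C13=C14 out of the cascade, and the C8 cation loses a C17 proton to the Al–CH3 bond (as CH4) to leave the 8(17)-olefin.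

Step 8
Reactants: 14 (3S,4S,5R,9S,10R,13E)-19-(tert-butyldimethylsilyloxy)-3-hydroxylabda-8(17),13-dien-15-yl hexadecanoate
Product: 15 O-[(3S,4S,5R,9S,10R,13E)-19-(tert-butyldimethylsilyloxy)-15-(hexadecanoyloxy)labda-8(17),13-dien-3-yl] 1H-imidazole-1-carbothioate
Conditions: 1,1'-thiocarbonyldiimidazole (3 equiv), DMAP (0.2 equiv), ClCH2CH2Cl, 70 °C
Reagents that add atoms: 1,1'-thiocarbonyldiimidazole S=C(n1ccnc1)n1ccnc1
Why: Thioacylation of the only free hydroxyl, the equatorial secondary 3β-OH, gives the Barton–McCombie precursor without affecting the silyl ether, the ester or the olefins.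

Step 9
Reactants: 15 O-[(3S,4S,5R,9S,10R,13E)-19-(tert-butyldimethylsilyloxy)-15-(hexadecanoyloxy)labda-8(17),13-dien-3-yl] 1H-imidazole-1-carbothioate
Product: 16 (4S,5R,9S,10R,13E)-19-(tert-butyldimethylsilyloxy)labda-8(17),13-dien-15-yl hexadecanoate
Conditions: Bu3SnH (2 equiv), AIBN (0.2 equiv), toluene, 100 °C
Reagents that add atoms: none
Why: Barton–McCombie radical deoxygenation replaces the C3 oxygen by hydrogen once it has served as the cyclization trigger, and the secondary C3 radical has neither a weak β-bond nor an olefin within reach, so the four ring stereocentres are untouched.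

Step 10
Reactants: 16 (4S,5R,9S,10R,13E)-19-(tert-butyldimethylsilyloxy)labda-8(17),13-dien-15-yl hexadecanoate
Product: 19 (4S,5R,9S,10R,13E)-15-(hexadecanoyloxy)labda-8(17),13-dien-19-oic acid, via primary alcohol 17 (not isolated), via aldehyde 18 (not isolated)
Conditions: CrO3, H2SO4, H2O, acetone, 0 °C to rt
Reagents that add atoms: water O
Why: Under Jones oxidation conditions the primary silyl ether is hydrolysed and the neopentyl alcohol is oxidised through the aldehyde hydrate to the C19 acid in one flask, a conversion that 19-hydroxy diterpenes with exocyclic olefins tolerate, and the quaternary C4 cannot epimerise.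

Step 11
Reactants: 19 (4S,5R,9S,10R,13E)-15-(hexadecanoyloxy)labda-8(17),13-dien-19-oic acid
Product: 20 methyl (4S,5R,9S,10R,13E)-15-(hexadecanoyloxy)labda-8(17),13-dien-19-oate
Conditions: Me3SiCHN2, toluene/MeOH 4:1, rt
Reagents that add atoms: (trimethylsilyl)diazomethane C[Si](C)(C)C=[N+]=[N-]
Why: O-Methylation of the hindered axial acid by the diazoalkane (proton transfer, then SN2 attack of the carboxylate on the methyldiazonium ion) needs no attack at the crowded carbonyl and leaves the palmitate and both olefins alone.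

**Compound list**

1 | (2E,6E)-farnesol | CC(C)=CCC/C(C)=C/CC/C(C)=C/CO | starting material
2 | palmitoyl chloride (hexadecanoyl chloride) | CCCCCCCCCCCCCCCC(=O)Cl | starting material
3 | (2E,6E)-3,7,11-trimethyldodeca-2,6,10-trien-1-yl hexadecanoate (farnesyl palmitate) | CC(C)=CCC/C(C)=C/CC/C(C)=C/COC(=O)CCCCCCCCCCCCCCC | intermediate
4 | (2E,6E,10E)-12-hydroxy-3,7,11-trimethyldodeca-2,6,10-trien-1-yl hexadecanoate | OC/C(C)=C/CC/C(C)=C/CC/C(C)=C/COC(=O)CCCCCCCCCCCCCCC | intermediate
5 | (2E,6E,10E)-3,7,11-trimethyl-12-oxododeca-2,6,10-trien-1-yl hexadecanoate (E-enal) | O=C/C(C)=C/CC/C(C)=C/CC/C(C)=C/COC(=O)CCCCCCCCCCCCCCC | intermediate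
6 | (2E,6E,10E)-3,7,11-trimethyltrideca-2,6,10,12-tetraen-1-yl hexadecanoate | C=C/C(C)=C/CC/C(C)=C/CC/C(C)=C/COC(=O)CCCCCCCCCCCCCCC | intermediate
7 | propargyl alcohol (prop-2-yn-1-ol) | C#CCO | starting material
8 | (Z)-[3-(bromomagnesiooxy)-2-methylprop-1-en-1-yl]magnesium bromide | C/C(CO[Mg]Br)=C/[Mg]Br | intermediate
9 | (Z)-3-iodo-2-methylprop-2-en-1-ol | C/C(CO)=C/I | intermediate
10 | 9-[(3E,7E,11E)-13-(hexadecanoyloxy)-3,7,11-trimethyltrideca-3,7,11-trien-1-yl]-9-borabicyclo[3.3.1]nonane | B1(CC/C(C)=C/CC/C(C)=C/CC/C(C)=C/COC(=O)CCCCCCCCCCCCCCC)C2CCCC1CCC2 | intermediate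
11 | (2E,6E,10E,14Z)-16-hydroxy-3,7,11,15-tetramethylhexadeca-2,6,10,14-tetraen-1-yl hexadecanoate | OC/C(C)=C\CC/C(C)=C/CC/C(C)=C/CC/C(C)=C/COC(=O)CCCCCCCCCCCCCCC | intermediate
12 | (2E,6E,10E)-13-[(2S,3R)-3-(hydroxymethyl)-3-methyloxiran-2-yl]-3,7,11-trimethyltrideca-2,6,10-trien-1-yl hexadecanoate (cis-epoxide) | OC[C@@]1(C)O[C@H]1CC/C(C)=C/CC/C(C)=C/CC/C(C)=C/COC(=O)CCCCCCCCCCCCCCC | intermediate
13 | (2E,6E,10E)-13-[(2S,3R)-3-(tert-butyldimethylsilyloxymethyl)-3-methyloxiran-2-yl]-3,7,11-trimethyltrideca-2,6,10-trien-1-yl hexadecanoate | CC(C)(C)[Si](C)(C)OC[C@@]1(C)O[C@H]1CC/C(C)=C/CC/C(C)=C/CC/C(C)=C/COC(=O)CCCCCCCCCCCCCCC | intermediate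
14 | (3S,4S,5R,9S,10R,13E)-19-(tert-butyldimethylsilyloxy)-3-hydroxylabda-8(17),13-dien-15-yl hexadecanoate (3β-OH equatorial, C19 axial β, 5α-H, 9α-H, 10β-CH3) | C=C1CC[C@@H]2[C@](C)(CC[C@H](O)[C@]2(C)CO[Si](C)(C)C(C)(C)C)[C@H]1CC/C(C)=C/COC(=O)CCCCCCCCCCCCCCC | intermediate
15 | O-[(3S,4S,5R,9S,10R,13E)-19-(tert-butyldimethylsilyloxy)-15-(hexadecanoyloxy)labda-8(17),13-dien-3-yl] 1H-imidazole-1-carbothioate | C=C1CC[C@@H]2[C@](C)(CC[C@H](OC(=S)n3ccnc3)[C@]2(C)CO[Si](C)(C)C(C)(C)C)[C@H]1CC/C(C)=C/COC(=O)CCCCCCCCCCCCCCC | intermediate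
16 | (4S,5R,9S,10R,13E)-19-(tert-butyldimethylsilyloxy)labda-8(17),13-dien-15-yl hexadecanoate | C=C1CC[C@@H]2[C@](C)(CCC[C@]2(C)CO[Si](C)(C)C(C)(C)C)[C@H]1CC/C(C)=C/COC(=O)CCCCCCCCCCCCCCC | intermediate
17 | (4S,5R,9S,10R,13E)-19-hydroxylabda-8(17),13-dien-15-yl hexadecanoate | C=C1CC[C@@H]2[C@](C)(CCC[C@]2(C)CO)[C@H]1CC/C(C)=C/COC(=O)CCCCCCCCCCCCCCC | intermediate
18 | (4S,5R,9S,10R,13E)-19-oxolabda-8(17),13-dien-15-yl hexadecanoate | C=C1CC[C@@H]2[C@](C)(CCC[C@]2(C)C=O)[C@H]1CC/C(C)=C/COC(=O)CCCCCCCCCCCCCCC | intermediate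
19 | (4S,5R,9S,10R,13E)-15-(hexadecanoyloxy)labda-8(17),13-dien-19-oic acid (isocupressic acid 15-palmitate) | C=C1CC[C@@H]2[C@](C)(CCC[C@]2(C)C(=O)O)[C@H]1CC/C(C)=C/COC(=O)CCCCCCCCCCCCCCC | intermediate
20 | methyl (4S,5R,9S,10R,13E)-15-(hexadecanoyloxy)labda-8(17),13-dien-19-oate (CNP0157008.1) | C=C1CC[C@@H]2[C@](C)(CCC[C@]2(C)C(=O)OC)[C@H]1CC/C(C)=C/COC(=O)CCCCCCCCCCCCCCC | target

**Totals and risks**

Total step count: 11. Longest linear sequence: 10 steps (steps 1, 2, 3, 5, 6, 7, 8, 9, 10, 11); step 4 is the side branch.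

The three steps most likely to fail:

Step 7 (epoxide-initiated bicyclization). The C8 cation can also lose a ring proton, giving the 7-ene and 8-ene isomers, which would have to be removed on AgNO3-impregnated silica. The epoxy silyl ether can rearrange to a carbonyl compound before ring A closes, and some material may stop after ring A. The fallback changes the way the cascade is ended. From 13, SnCl4 (CH2Cl2, −78 °C) is used so that the C8 cation is captured by chloride on its open α face, giving the equatorial tertiary chloride 8α-chloro-3β-hydroxy-19-(tert-butyldimethylsilyloxy)labd-13-en-15-yl hexadecanoate F1. In the locked trans-decalin the equatorial C–Cl bond is antiperiplanar only to the C17 hydrogens, so E2 elimination with DBU (toluene, 100 °C) can give only the 8(17)-olefin, and the route is rejoined at 14.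

Step 5 (hydroboration and B-alkyl Suzuki coupling). Zerovalent palladium may ionise the allylic palmitate, and the carbonate base is weak for transmetalation of the alkylborane. The fallback moves the ester past the coupling. From 6, K2CO3 in MeOH removes the palmitate to give (2E,6E,10E)-3,7,11-trimethyltrideca-2,6,10,12-tetraen-1-ol F2, and 9 is silylated (TBSCl, imidazole) to (Z)-tert-butyl[(3-iodo-2-methylprop-2-en-1-yl)oxy]dimethylsilane F3. Hydroboration of F2 with 9-BBN (2.2 equiv) and coupling with F3 (Pd(dppf)Cl2, Cs2CO3, DMF/H2O, no allylic ester present) gives (2E,6E,10E,14Z)-16-(tert-butyldimethylsilyloxy)-3,7,11,15-tetramethylhexadeca-2,6,10,14-tetraen-1-ol F4. Acylation with 2 (Et3N, DMAP) gives (2E,6E,10E,14Z)-16-(tert-butyldimethylsilyloxy)-3,7,11,15-tetramethylhexadeca-2,6,10,14-tetraen-1-yl hexadecanoate F5, and HF·pyridine removes the silyl group to rejoin the route at 11.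

Step 2 (allylic oxidation). Conversion is modest, and over-oxidation and some attack at the internal olefin are expected. The fallback replaces C–H oxidation by olefin metathesis. From 3, cross-metathesis with methacrolein (second-generation Hoveyda–Grubbs catalyst, CH2Cl2, 40 °C) exchanges the terminal isopropylidene group, the only unhindered trisubstituted olefin, for the E-enal and so gives 5 directly as an isolated compound. Methylenation with Ph3P=CH2 (THF, −78 °C to rt) rejoins the route at 6. This fallback makes no compound outside the list (F0).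

**Further compounds**

F1 | step 7 | 8α-chloro-3β-hydroxy-19-(tert-butyldimethylsilyloxy)labd-13E-en-15-yl hexadecanoate (8β-CH3 axial, 8α-Cl equatorial) | C[C@@]1(Cl)CC[C@@H]2[C@](C)(CC[C@H](O)[C@]2(C)CO[Si](C)(C)C(C)(C)C)[C@H]1CC/C(C)=C/COC(=O)CCCCCCCCCCCCCCC
F2 | step 5 | (2E,6E,10E)-3,7,11-trimethyltrideca-2,6,10,12-tetraen-1-ol | C=C/C(C)=C/CC/C(C)=C/CC/C(C)=C/CO
F3 | step 5 | (Z)-tert-butyl[(3-iodo-2-methylprop-2-en-1-yl)oxy]dimethylsilane | C/C(CO[Si](C)(C)C(C)(C)C)=C/I
F4 | step 5 | (2E,6E,10E,14Z)-16-(tert-butyldimethylsilyloxy)-3,7,11,15-tetramethylhexadeca-2,6,10,14-tetraen-1-ol | CC(C)(C)[Si](C)(C)OC/C(C)=C\CC/C(C)=C/CC/C(C)=C/CC/C(C)=C/CO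
F5 | step 5 | (2E,6E,10E,14Z)-16-(tert-butyldimethylsilyloxy)-3,7,11,15-tetramethylhexadeca-2,6,10,14-tetraen-1-yl hexadecanoate | CC(C)(C)[Si](C)(C)OC/C(C)=C\CC/C(C)=C/CC/C(C)=C/CC/C(C)=C/COC(=O)CCCCCCCCCCCCCCC
F0 | step 2 | none | none
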